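All constants are made up; the run is a simulation.

Amounts first: Q and D start equal, so I follow r and d, the fractions of their own charges still left.

the same everywhere: Q 0.17 M; J 3.00 equiv; G 0.5 mol%; D 0.17 M; time 15 h

| run | temperature |
|---|---|
| ochre | −20 °C |
| violet | 5 °C |
| amber | 30 °C |

    J + G + Q → G + X (k1 = 0.398 L² mol⁻² s⁻¹, Ea1 = 36.0 kJ mol⁻¹)
    J + G + D → G + L (k2 = 0.00420 L² mol⁻² s⁻¹, Ea2 = 38.0 kJ mol⁻¹)
    2 G → G2 (k3 = 0.183 L mol⁻¹ s⁻¹, Ea3 = 47.0 kJ mol⁻¹)
    (constants at −20 °C)

- G is single-handed; Q and D are mirror images of each other, charged as a racemate, each of them at the stated concentration
- a step written with two of one species runs at k times the square of its concentration and takes two of it each time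
- constants are those at −20 °C; use the activation energies for any other temperature
- an excess is the difference of the two amounts in percent of their sum
- an excess is below zero if the other one leads

- which flask leads in excess of X over L ("all alike" within 1.5 percentage points) (ochre / violet / amber / all alike)
- excess of X over L at the end, ochre
- excess of X over L at the end, violet
- excess of X over L at the end, amber

Dividing the loss of Q by the loss of D cancels J, G and time, leaving ln r = s ln d, where s is the constant of the Q step over that of the D step. This s is the selectivity factor, and it comes to 94.8 in ochre, 87.0 in violet and 81.0 in amber.

I take violet between two extremes. If G were lost at once, the first small turnover would give X over L equal to s, an excess of 97.7%. If G stayed at its charge and J did too, d would be 60.8%, r would be hardly any, and the excess would fall to 43.7%.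

G pairs off by second-order loss. Integrating G over time gives an exposure of 7.87 M·s in ochre, 1.78 M·s in violet and 0.447 M·s in amber; violet's is far less than its full charge would give, so I place violet between the two extremes. Letting J fall with Q and ignoring the small draw by D, I integrate for r: 26.0% in ochre, 24.5% in violet and 27.5% in amber. The rule then gives excesses of 96.3%, 95.8% and 95.7%. Their spread is less than the margin, so I call them all alike.

The forecast says all alike, with 96.2%, 95.8% and 95.7%: “With D barely consumed in each case, the excess sits near 96% throughout”. In ochre it stands 0.100 percentage points below mine.

The simulation gives all alike, with 96.3%, 95.8% and 95.7%. In violet the Q step outruns the D step by 54 at 0.402 h and by 22 at 15.0 h, and s times the Q left over the D left comes to 21.7. The neighbour of violet with 12.0 equiv of J ends with 0.20% of its Q, from which s puts D at 93.1% against 93% in the flask, and that neighbour's excess stands at 87.1%.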